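**Retrosynthetic overview**
1. Target ⇐ last C–C bond (C8–CH2) by intramolecular C-alkylation of a β-keto amide with an aryl-tethered α-chloroketone; the γ-keto amide then closes to the hydroxy lactam.
2. ⇐ rings B and A together by an intramolecular Diels–Alder reaction of a ring-C-bound (E,E)-triene with an (E)-enone (sets C4, C5, C10, C1).
3. ⇐ side arms grown from a ring-C α-hydroxy ester: Mitsunobu aryl ether at C6 (inversion), Wittig chains at C5 and at C4.
4. ⇐ ring-C stereocentres from a BINOL–titanium glyoxylate–ene desymmetrisation of an achiral 1,4-cyclohexadiene (C16, C11, C6) and a hydroxyl-directed hydrogenation (C12, C14).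
5. ⇐ that diene from Birch reductive methylation of methyl 3,5-dimethylbenzoate. Ring order: C (from the arene), then B + A in one step, then the 13-membered ring and the lactam.

Assumption: the C8 and hemiaminal C7 configurations of the target are the thermodynamically preferred ones in the bridged macrocycle (C8 equilibrates by enolisation, C7 by ring–chain tautomerism), and ethyl 3-oxo-4-(triphenylphosphoranylidene)butanoate is bought.

Atom labels used below (not IUPAC): ring A = C1 (methyl, vinyl), C2=C3 (methyl), C4, C5, C10; ring B = C4, C5, C6 (aryloxy), C11, C16; ring C = C11, C12 (methyl), C13, C14 (methyl), C15, C16 (methyl); C9 = ketone carbon on C10; C8 = lactam CH; C7 = hemiaminal carbon. "Upper face" of ring C is the face of the C16 methyl.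

**Step 1**
Reactants: 1 methyl 3,5-dimethylbenzoate
Product: 3 methyl 1,3,5-trimethylcyclohexa-2,5-diene-1-carboxylate, via lithium ester dienolate 2 (not isolated)
Conditions: Li (2.2 equiv), NH3(l)/THF, t-BuOH (1 equiv), −78 °C; then MeI, −78 °C to rt
Reagents that add atoms: iodomethane CI
Why: Birch reduction gives the cross-conjugated dienolate, which is methylated at the ipso carbon (Birch reductive alkylation); the arene becomes the future ring C with the C16 methyl, and the product is achiral (mirror plane through C16 and C13), so no stereocentre is set.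

**Step 2**
Reactants: 3 methyl 1,3,5-trimethylcyclohexa-2,5-diene-1-carboxylate
Product: 4 1,3,5-trimethylcyclohexa-2,5-diene-1-carbaldehyde
Conditions: i-Bu2AlH (1.1 equiv), CH2Cl2, −78 °C; aq. potassium sodium tartrate
Reagents that add atoms: none
Why: Partial hydride reduction of a hindered α-quaternary ester stops at the aluminium hemiacetal at −78 °C and gives the aldehyde (future C4) on work-up (ester-to-aldehyde reduction); no stereocentre.

**Step 3**
Reactants: 4 1,3,5-trimethylcyclohexa-2,5-diene-1-carbaldehyde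
Product: 5 2-(1,3,5-trimethylcyclohexa-2,5-dien-1-yl)-1,3-dioxolane
Conditions: HOCH2CH2OH, PPTS (cat.), benzene, reflux, Dean–Stark
Reagents that add atoms: ethylene glycol OCCO
Why: Acid-catalysed acetalisation masks C4 and turns it into a bulky sp3 group that shields the lower face of both alkenes; no stereocentre.

**Step 4**
Reactants: 5 2-(1,3,5-trimethylcyclohexa-2,5-dien-1-yl)-1,3-dioxolane; 6 methyl glyoxylate
Product: 7 methyl (2S)-2-[(1R,6R)-6-(1,3-dioxolan-2-yl)-2,4,6-trimethylcyclohexa-2,4-dien-1-yl]-2-hydroxyacetate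
Conditions: TiCl2(O-i-Pr)2/(S)-BINOL (10 mol%), 6 (1.1 equiv), 4 Å MS, CH2Cl2, −30 °C
Reagents that add atoms: none
Why: Proposed new method: a catalytic enantioselective carbonyl–ene reaction used to desymmetrise the diene; the titanium-chelated glyoxylate carbon bonds to the less substituted alkene carbon C11 on the face anti to the dioxolane while a doubly allylic C13–H is transferred through a six-membered ene transition state (ester exo, formyl hydrogen towards the C16 methyl), and the catalyst's fixed glyoxylate face (2S, mirror of the sense known for the R ligand) is matched with only one of the two enantiotopic alkenes, so C16, C11 and C6 are set together; closest known type is the BINOL–titanium glyoxylate–ene reaction of trisubstituted alkenes and its use on symmetric bis-alkenes.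

**Step 5**
Reactants: 7 methyl (2S)-2-[(1R,6R)-6-(1,3-dioxolan-2-yl)-2,4,6-trimethylcyclohexa-2,4-dien-1-yl]-2-hydroxyacetate
Product: 8 methyl (2S)-2-[(1R,2R,4R,6S)-2-(1,3-dioxolan-2-yl)-2,4,6-trimethylcyclohexyl]-2-hydroxyacetate
Conditions: [Ir(cod)(PCy3)(py)]PF6 (5 mol%), H2 (1 atm), CH2Cl2, rt
Reagents that add atoms: none
Why: Hydroxyl-directed hydrogenation: the iridium centre is held by the C6 hydroxyl on the upper face (the lower face is also blocked by the dioxolane) and delivers hydrogen to both ring alkenes from that face, so the C12 and C14 methyls end cis to the dioxolane.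

**Step 6**
Reactants: 9 1-(benzyloxy)-4-bromobenzene; 10 (S)-epichlorohydrin
Product: 12 (2S)-1-[4-(benzyloxy)phenyl]-3-chloropropan-2-ol, via aryl Grignard reagent 11 (not isolated)
Conditions: Mg, THF, 40 °C; then CuI (10 mol%), 10, −40 to 0 °C; aq. NH4Cl
Reagents that add atoms: none
Why: Copper-catalysed Grignard opening of the epoxide at its terminal carbon leaves the stereocentre of 10 untouched (chlorohydrin synthesis).

**Step 7**
Reactants: 12 (2S)-1-[4-(benzyloxy)phenyl]-3-chloropropan-2-ol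
Product: 13 {[(2S)-1-[4-(benzyloxy)phenyl]-3-chloropropan-2-yl]oxy}(tert-butyl)diphenylsilane
Conditions: t-BuPh2SiCl, imidazole, DMF, rt
Reagents that add atoms: tert-butyl(chloro)diphenylsilane CC(C)(C)[Si](Cl)(c1ccccc1)c1ccccc1
Why: Standard silylation; the robust silyl ether keeps the chlorohydrin from closing to an epoxide under the later basic steps.

**Step 8**
Reactants: 13 {[(2S)-1-[4-(benzyloxy)phenyl]-3-chloropropan-2-yl]oxy}(tert-butyl)diphenylsilane
Product: 14 4-[(2S)-2-{[tert-butyl(diphenyl)silyl]oxy}-3-chloropropyl]phenol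
Conditions: H2 (1 atm), 10% Pd/C, EtOAc, rt
Reagents that add atoms: none
Why: Hydrogenolysis of the benzyl ether; the alkyl chloride and silyl ether are inert.

**Step 9**
Reactants: 8 methyl (2S)-2-[(1R,2R,4R,6S)-2-(1,3-dioxolan-2-yl)-2,4,6-trimethylcyclohexyl]-2-hydroxyacetate; 14 4-[(2S)-2-{[tert-butyl(diphenyl)silyl]oxy}-3-chloropropyl]phenol
Product: 15 methyl (2R)-2-{4-[(2S)-2-{[tert-butyl(diphenyl)silyl]oxy}-3-chloropropyl]phenoxy}-2-[(1R,2R,4R,6S)-2-(1,3-dioxolan-2-yl)-2,4,6-trimethylcyclohexyl]acetate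
Conditions: PBu3, 1,1'-(azodicarbonyl)dipiperidine, toluene, 0 to 60 °C
Reagents that add atoms: none
Why: Mitsunobu etherification: SN2 displacement of the phosphonium-activated α-hydroxy ester by the phenoxide inverts C6 to the configuration of the target, the adjacent ester accelerating the displacement.

**Step 10**
Reactants: 16 ethyl 3-oxo-4-(triphenylphosphoranylidene)butanoate
Product: 17 3-oxo-4-(triphenylphosphoranylidene)butanamide
Conditions: NH3 (7 M in MeOH), sealed tube, 50 °C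
Reagents that add atoms: ammonia N
Why: Ester ammonolysis; the ylide-conjugated ketone is deactivated, so the primary β-keto amide forms without enamine formation.

**Step 11**
Reactants: 15 methyl (2R)-2-{4-[(2S)-2-{[tert-butyl(diphenyl)silyl]oxy}-3-chloropropyl]phenoxy}-2-[(1R,2R,4R,6S)-2-(1,3-dioxolan-2-yl)-2,4,6-trimethylcyclohexyl]acetate; 17 3-oxo-4-(triphenylphosphoranylidene)butanamide
Product: 19 (4E,6S)-6-{4-[(2S)-2-{[tert-butyl(diphenyl)silyl]oxy}-3-chloropropyl]phenoxy}-6-[(1R,2R,4R,6S)-2-(1,3-dioxolan-2-yl)-2,4,6-trimethylcyclohexyl]-3-oxohex-4-enamide, via α-aryloxy aldehyde 18 (not isolated)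
Conditions: i-Bu2AlH (1.1 equiv), CH2Cl2, −78 °C; MeOH; then 17 (2 equiv), −78 to 40 °C
Reagents that add atoms: none
Why: Ester-to-aldehyde reduction followed by in situ Wittig olefination with the acyl-stabilised ylide gives the E-enone and avoids handling the epimerisable aldehyde, so C6 is kept.

**Step 12**
Reactants: 19 (dioxolane enone β-keto amide from step 11)
Product: 20 (4E,6S)-6-{4-[(2S)-2-{[tert-butyl(diphenyl)silyl]oxy}-3-chloropropyl]phenoxy}-6-[(1R,2R,4R,6S)-2-formyl-2,4,6-trimethylcyclohexyl]-3-oxohex-4-enamide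
Conditions: 2 M aq. HCl/THF (1:4), 40 °C
Reagents that add atoms: water O
Why: Acetal hydrolysis frees the non-enolisable C4 aldehyde; the silyl ether, aryl ether and enone tolerate dilute acid.

**Step 13**
Reactants: 20 (C4 aldehyde from step 12)
Product: 21 (4E,6S)-6-{4-[(2S)-2-{[tert-butyl(diphenyl)silyl]oxy}-3-chloropropyl]phenoxy}-6-{(1R,2S,4R,6S)-2,4,6-trimethyl-2-[(1E)-2-methyl-3-oxoprop-1-en-1-yl]cyclohexyl}-3-oxohex-4-enamide
Conditions: Ph3P=C(CH3)CHO (3 equiv), toluene, 100 °C
Reagents that add atoms: 2-(triphenylphosphoranylidene)propanal CC(C=O)=P(c1ccccc1)(c1ccccc1)c1ccccc1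
Why: Wittig reaction of a stabilised ylide with the aldehyde gives the (E)-trisubstituted enal (C4=C3, C16 trans to C2); it does not touch the ketone or the enone.

**Step 14**
Reactants: 21 (enal from step 13)
Product: 22 (4E,6S)-6-{4-[(2S)-2-{[tert-butyl(diphenyl)silyl]oxy}-3-chloropropyl]phenoxy}-6-{(1R,2S,4R,6S)-2-[(1E,3E)-2,4-dimethyl-5-oxopenta-1,3-dien-1-yl]-2,4,6-trimethylcyclohexyl}-3-oxohex-4-enamide
Conditions: Ph3P=C(CH3)CHO (2 equiv), benzene, 80 °C
Reagents that add atoms: 2-(triphenylphosphoranylidene)propanal CC(C=O)=P(c1ccccc1)(c1ccccc1)c1ccccc1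
Why: Second Wittig reaction with the same stabilised ylide sets the C2=C1 geometry (E, formyl carbon trans to C3); the formyl-substituted diene is too electron-poor to cycloadd at this temperature.

**Step 15**
Reactants: 22 (dienal from step 14)
Product: 23 (4E,6S)-6-{4-[(2S)-2-{[tert-butyl(diphenyl)silyl]oxy}-3-chloropropyl]phenoxy}-6-{(1R,2S,4R,6S)-2-[(1E,3E)-2,4-dimethylhexa-1,3,5-trien-1-yl]-2,4,6-trimethylcyclohexyl}-3-oxohex-4-enamide
Conditions: Ph3PCH3Br, KN(SiMe3)2 (3.5 equiv of ylide), THF, −78 to 0 °C; aq. NH4Cl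
Reagents that add atoms: methyltriphenylphosphonium bromide C[P+](c1ccccc1)(c1ccccc1)c1ccccc1.[Br-]
Why: Wittig methylenation of the aldehyde; the first equivalents of ylide deprotonate the β-keto amide, which protects the enone carbonyl as its enolate.

**Step 16**
Reactants: 23 (tetraene from step 15)
Product: 24 Diels–Alder adduct: trans-fused 6-5-6 tricycle (rings A, B, C) carrying the C1 methyl and vinyl, the C3, C12, C14 and C16 methyls, the C6 4-[(2S)-2-{[tert-butyl(diphenyl)silyl]oxy}-3-chloropropyl]phenoxy group and the C10 3-amino-1,3-dioxopropyl chain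
Conditions: toluene (5 mM), BHT (cat.), 120 °C, sealed tube
Reagents that add atoms: none
Why: Intramolecular Diels–Alder reaction: the endo transition state (C9 carbonyl under the diene) gives the trans ring B/A fusion, the E-enone places the C10 acyl trans to C6, and the diene geometry (vinyl outside, methyl inside) fixes C1; allylic 1,3-strain with the C3 methyl keeps the C16 methyl in the diene plane and so selects the diene face, setting C4, C5, C10 and C1.

**Step 17**
Reactants: 24 (Diels–Alder adduct from step 16)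
Product: 25 tricyclic chlorohydrin: as 24 with a free (2S)-3-chloro-2-hydroxypropyl group on the aryl ring
Conditions: HF·pyridine, THF/pyridine, 0 °C to rt
Reagents that add atoms: none
Why: Fluoride-mediated desilylation under acidic buffering keeps the chlorohydrin from closing to the epoxide; no stereocentre changes.

**Step 18**
Reactants: 25 (tricyclic chlorohydrin from step 17)
Product: 26 tricyclic α-chloroketone: as 25 with a 3-chloro-2-oxopropyl group on the aryl ring
Conditions: Dess–Martin periodinane, NaHCO3, CH2Cl2, 0 °C to rt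
Reagents that add atoms: none
Why: Dess–Martin oxidation of the secondary alcohol gives the α-chloroketone (C7 carbonyl) without touching the alkenes or the β-keto amide.

**Step 19**
Reactants: 26 (tricyclic α-chloroketone from step 18)
Product: 28 CNP0450261.1 (target), via macrocyclic γ-keto amide 27 (not isolated)
Conditions: Cs2CO3 (2 equiv), MeCN (1 mM, slow addition), 40 °C
Reagents that add atoms: none
Why: Intramolecular SN2 C-alkylation of the soft β-keto amide carbon C8 by the α-chloroketone closes the 13-membered ring, and the amide nitrogen then adds to the C7 ketone to give the hydroxy lactam; C8 and C7 settle under equilibrium control.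

**Compound list**
1 | methyl 3,5-dimethylbenzoate | COC(=O)c1cc(C)cc(C)c1 | starting material
2 | lithium ester dienolate | [Li+].COC([O-])=C1C=C(C)CC(C)=C1 | intermediate
3 | methyl 1,3,5-trimethylcyclohexa-2,5-diene-1-carboxylate | COC(=O)C1(C)C=C(C)CC(C)=C1 | intermediate
4 | 1,3,5-trimethylcyclohexa-2,5-diene-1-carbaldehyde | O=CC1(C)C=C(C)CC(C)=C1 | intermediate
5 | 2-(1,3,5-trimethylcyclohexa-2,5-dien-1-yl)-1,3-dioxolane | CC1=CC(C)(C2OCCO2)C=C(C)C1 | intermediate
6 | methyl glyoxylate | COC(=O)C=O | starting material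
7 | methyl (2S)-2-[(1R,6R)-6-(1,3-dioxolan-2-yl)-2,4,6-trimethylcyclohexa-2,4-dien-1-yl]-2-hydroxyacetate | COC(=O)[C@@H](O)[C@@H]1C(C)=CC(C)=C[C@]1(C2OCCO2)C | intermediate
8 | methyl (2S)-2-[(1R,2R,4R,6S)-2-(1,3-dioxolan-2-yl)-2,4,6-trimethylcyclohexyl]-2-hydroxyacetate | COC(=O)[C@@H](O)[C@@H]1[C@@H](C)C[C@@H](C)C[C@]1(C2OCCO2)C | intermediate
9 | 1-(benzyloxy)-4-bromobenzene | Brc1ccc(OCc2ccccc2)cc1 | starting material
10 | (S)-epichlorohydrin | ClC[C@@H]1CO1 | starting material
11 | [4-(benzyloxy)phenyl]magnesium bromide | Br[Mg]c1ccc(OCc2ccccc2)cc1 | intermediate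
12 | (2S)-1-[4-(benzyloxy)phenyl]-3-chloropropan-2-ol | ClC[C@@H](O)Cc1ccc(OCc2ccccc2)cc1 | intermediate
13 | {[(2S)-1-[4-(benzyloxy)phenyl]-3-chloropropan-2-yl]oxy}(tert-butyl)diphenylsilane | ClC[C@@H](O[Si](c1ccccc1)(c1ccccc1)C(C)(C)C)Cc1ccc(OCc2ccccc2)cc1 | intermediate
14 | 4-[(2S)-2-{[tert-butyl(diphenyl)silyl]oxy}-3-chloropropyl]phenol | ClC[C@@H](O[Si](c1ccccc1)(c1ccccc1)C(C)(C)C)Cc1ccc(O)cc1 | intermediate
15 | methyl (2R)-2-{4-[(2S)-2-{[tert-butyl(diphenyl)silyl]oxy}-3-chloropropyl]phenoxy}-2-[(1R,2R,4R,6S)-2-(1,3-dioxolan-2-yl)-2,4,6-trimethylcyclohexyl]acetate | COC(=O)[C@H](Oc1ccc(cc1)C[C@@H](CCl)O[Si](c1ccccc1)(c1ccccc1)C(C)(C)C)[C@@H]1[C@@H](C)C[C@@H](C)C[C@]1(C2OCCO2)C | intermediate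
16 | ethyl 3-oxo-4-(triphenylphosphoranylidene)butanoate | CCOC(=O)CC(=O)C=P(c1ccccc1)(c1ccccc1)c1ccccc1 | starting material
17 | 3-oxo-4-(triphenylphosphoranylidene)butanamide | NC(=O)CC(=O)C=P(c1ccccc1)(c1ccccc1)c1ccccc1 | intermediate
18 | (2R)-2-{4-[(2S)-2-{[tert-butyl(diphenyl)silyl]oxy}-3-chloropropyl]phenoxy}-2-[(1R,2R,4R,6S)-2-(1,3-dioxolan-2-yl)-2,4,6-trimethylcyclohexyl]acetaldehyde | O=C[C@H](Oc1ccc(cc1)C[C@@H](CCl)O[Si](c1ccccc1)(c1ccccc1)C(C)(C)C)[C@@H]1[C@@H](C)C[C@@H](C)C[C@]1(C2OCCO2)C | intermediate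
19 | (4E,6S)-6-{4-[(2S)-2-{[tert-butyl(diphenyl)silyl]oxy}-3-chloropropyl]phenoxy}-6-[(1R,2R,4R,6S)-2-(1,3-dioxolan-2-yl)-2,4,6-trimethylcyclohexyl]-3-oxohex-4-enamide | NC(=O)CC(=O)/C=C/[C@H](Oc1ccc(cc1)C[C@@H](CCl)O[Si](c1ccccc1)(c1ccccc1)C(C)(C)C)[C@@H]1[C@@H](C)C[C@@H](C)C[C@]1(C2OCCO2)C | intermediate
20 | (4E,6S)-6-{4-[(2S)-2-{[tert-butyl(diphenyl)silyl]oxy}-3-chloropropyl]phenoxy}-6-[(1R,2R,4R,6S)-2-formyl-2,4,6-trimethylcyclohexyl]-3-oxohex-4-enamide | NC(=O)CC(=O)/C=C/[C@H](Oc1ccc(cc1)C[C@@H](CCl)O[Si](c1ccccc1)(c1ccccc1)C(C)(C)C)[C@@H]1[C@@H](C)C[C@@H](C)C[C@]1(C=O)C | intermediate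
21 | (4E,6S)-6-{4-[(2S)-2-{[tert-butyl(diphenyl)silyl]oxy}-3-chloropropyl]phenoxy}-6-{(1R,2S,4R,6S)-2,4,6-trimethyl-2-[(1E)-2-methyl-3-oxoprop-1-en-1-yl]cyclohexyl}-3-oxohex-4-enamide | NC(=O)CC(=O)/C=C/[C@H](Oc1ccc(cc1)C[C@@H](CCl)O[Si](c1ccccc1)(c1ccccc1)C(C)(C)C)[C@@H]1[C@@H](C)C[C@@H](C)C[C@]1(/C=C(/C=O)C)C | intermediate
22 | (4E,6S)-6-{4-[(2S)-2-{[tert-butyl(diphenyl)silyl]oxy}-3-chloropropyl]phenoxy}-6-{(1R,2S,4R,6S)-2-[(1E,3E)-2,4-dimethyl-5-oxopenta-1,3-dien-1-yl]-2,4,6-trimethylcyclohexyl}-3-oxohex-4-enamide | NC(=O)CC(=O)/C=C/[C@H](Oc1ccc(cc1)C[C@@H](CCl)O[Si](c1ccccc1)(c1ccccc1)C(C)(C)C)[C@@H]1[C@@H](C)C[C@@H](C)C[C@]1(/C=C(/C=C(/C=O)C)C)C | intermediate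
23 | (4E,6S)-6-{4-[(2S)-2-{[tert-butyl(diphenyl)silyl]oxy}-3-chloropropyl]phenoxy}-6-{(1R,2S,4R,6S)-2-[(1E,3E)-2,4-dimethylhexa-1,3,5-trien-1-yl]-2,4,6-trimethylcyclohexyl}-3-oxohex-4-enamide | NC(=O)CC(=O)/C=C/[C@H](Oc1ccc(cc1)C[C@@H](CCl)O[Si](c1ccccc1)(c1ccccc1)C(C)(C)C)[C@@H]1[C@@H](C)C[C@@H](C)C[C@]1(/C=C(/C=C(/C=C)C)C)C | intermediate
24 | Diels–Alder adduct (rings A, B, C; silyl-protected chlorohydrin on the aryl ring; β-keto amide on C10) | C=C[C@@]1(C)C=C(C)[C@@H]2[C@H]([C@H](Oc3ccc(cc3)C[C@@H](CCl)O[Si](c3ccccc3)(c3ccccc3)C(C)(C)C)[C@@H]3[C@@H](C)C[C@@H](C)C[C@]32C)[C@H]1C(=O)CC(N)=O | intermediate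
25 | tricyclic chlorohydrin β-keto amide | C=C[C@@]1(C)C=C(C)[C@@H]2[C@H]([C@H](Oc3ccc(cc3)C[C@@H](CCl)O)[C@@H]3[C@@H](C)C[C@@H](C)C[C@]32C)[C@H]1C(=O)CC(N)=O | intermediate
26 | tricyclic α-chloroketone β-keto amide | C=C[C@@]1(C)C=C(C)[C@@H]2[C@H]([C@H](Oc3ccc(cc3)CC(=O)CCl)[C@@H]3[C@@H](C)C[C@@H](C)C[C@]32C)[C@H]1C(=O)CC(N)=O | intermediate
27 | macrocyclic γ-keto amide (open form of the hydroxy lactam) | C=C[C@@]1(C)C=C(C)[C@@H]2[C@@H]3[C@H](Oc4ccc(cc4)CC(=O)C[C@H](C(N)=O)C(=O)[C@H]31)[C@@H]1[C@@H](C)C[C@@H](C)C[C@]12C | intermediate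
28 | CNP0450261.1 | C=C[C@@]1(C)C=C(C)[C@@H]2[C@@H]3[C@H](Oc4ccc(cc4)C[C@@]4(O)C[C@H](C(=O)N4)C(=O)[C@H]31)[C@@H]1[C@@H](C)C[C@@H](C)C[C@]12C | target

**Step count and risks**
Total step count: 19. Longest linear sequence: 15 steps (steps 1–5, 9, 11–19).

Most likely to fail, first: step 4. The ene reaction must form a bond at an alkene carbon next to a quaternary centre, on the face anti to the acetal, with the catalyst choosing between the two alkenes, and the conjugated diene product may react again with the glyoxylate. The fallback sets out from 5 and comes back at 7. It replaces catalyst control by a covalent auxiliary and a stronger Lewis acid: 5 is treated with the glyoxylate ester of (1R,2S,5R)-8-phenylmenthol and SnCl4 in CH2Cl2 at −78 °C, the phenyl group blocking one carbonyl face, to give the 8-phenylmenthyl ester of the ene adduct F1. Transesterification with K2CO3 in methanol then gives 7 and returns the auxiliary.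

Second: step 9. Backside attack at C6 is hindered by the neighbouring tertiary and quaternary ring carbons, and elimination may compete. The fallback sets out from 8 and comes back at 15. It makes C6 an electrophilic carbene carbon, so no backside attack is needed: Dess–Martin oxidation of 8 gives the α-keto ester F2, condensation with tosylhydrazine gives the tosylhydrazone F3, and DBU converts it into the α-diazo ester F4 (Bamford–Stevens). O–H insertion into phenol 14, catalysed by Cu(MeCN)4PF6 with a chiral spiro-bis(oxazoline) ligand, then gives 15 with the C6 configuration set by the catalyst.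

Third: step 19. The 13-membered para-cyclophane is strained, so oligomerisation, O-alkylation or Favorskii-type loss of the chloroketone may win. The fallback sets out from 25 and comes back at 27. It closes the ring while C7 is still an sp3 carbinol, which is less strained: K2CO3 in methanol turns chlorohydrin 25 into the epoxide F5, and Cs2CO3 with LiClO4 in dilute MeCN opens the epoxide at its terminal carbon with the β-keto amide carbon C8 to give the macrocyclic hydroxy keto amide F6. Dess–Martin oxidation of F6 gives 27, which closes to 28 as in the main route.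

**Further compounds**
F1 | step 4 | (1R,2S,5R)-8-phenylmenthyl (2S)-2-[(1R,6R)-6-(1,3-dioxolan-2-yl)-2,4,6-trimethylcyclohexa-2,4-dien-1-yl]-2-hydroxyacetate | C[C@@H]1CC[C@H]([C@@H](C1)OC(=O)[C@@H](O)[C@@H]1C(C)=CC(C)=C[C@]1(C2OCCO2)C)C(C)(C)c1ccccc1
F2 | step 9 | methyl 2-[(1R,2R,4R,6S)-2-(1,3-dioxolan-2-yl)-2,4,6-trimethylcyclohexyl]-2-oxoacetate | COC(=O)C(=O)[C@@H]1[C@@H](C)C[C@@H](C)C[C@]1(C2OCCO2)C
F3 | step 9 | tosylhydrazone of F2 | COC(=O)C(=NNS(=O)(=O)c1ccc(C)cc1)[C@@H]1[C@@H](C)C[C@@H](C)C[C@]1(C2OCCO2)C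
F4 | step 9 | methyl 2-diazo-2-[(1R,2R,4R,6S)-2-(1,3-dioxolan-2-yl)-2,4,6-trimethylcyclohexyl]acetate | COC(=O)C(=[N+]=[N-])[C@@H]1[C@@H](C)C[C@@H](C)C[C@]1(C2OCCO2)C
F5 | step 19 | tricyclic epoxide β-keto amide (aryl ring carries a (2S)-oxiran-2-ylmethyl group) | C=C[C@@]1(C)C=C(C)[C@@H]2[C@H]([C@H](Oc3ccc(cc3)C[C@@H]3OC3)[C@@H]3[C@@H](C)C[C@@H](C)C[C@]32C)[C@H]1C(=O)CC(N)=O
F6 | step 19 | macrocyclic hydroxy keto amide (C7 carbinol) | C=C[C@@]1(C)C=C(C)[C@@H]2[C@@H]3[C@H](Oc4ccc(cc4)C[C@H](O)C[C@H](C(N)=O)C(=O)[C@H]31)[C@@H]1[C@@H](C)C[C@@H](C)C[C@]12C
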